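Ring C of the flavan is disconnected at C2–C3. The feature exploited is that O1–C2–C1' is already the O–C(=O)–aryl unit of a ring B benzoate on the C8a phenol oxygen of ring A. C4–C3 is an acetaldehyde arm on C4a, so only the C2–C3 bond is missing. In one operation low-valent titanium joins ester carbon C2 to aldehyde carbon C3, removes both carbonyl oxygens and closes ring C as an achiral 2-aryl-4H-chromene. The precursor is a MOM-protected 2-(2-oxoethyl)phenyl 3-bromobenzoate made by plain esterification. One reagent-controlled syn hydroboration then sets C2 and C3, and the bromine carries the late C5' geranylation.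

Key step: step 9

Assumption on step 10: IpcBH2 from (+)-α-pinene converts 1-phenylcyclohexene into the (1S,2R)-trans alcohol, which is the spatial counterpart of the (2R,3S)-flavan-3-ol. The same facial sense is assumed for the chromene. If it proves opposite, the reagent from (−)-α-pinene is used instead.

Remark on step 9: the titanium-bound intermediate sits on a cluster or surface and is drawn formally as a TiCl2 chelate.

Remark on precursor design:
- Bromine, not the geranyl chain, occupies C5' until both alkene-consuming steps (8 and 10) are past.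
- The sensitive arylacetaldehyde is unmasked from an allyl group directly before the coupling.
- O3 is later carried as a TES ether, because an alkyl MOM ether would prolong the final acid exposure.

Step 1
Reactants: 1 phloroglucinol
Product: 2 3,5-bis(methoxymethoxy)phenol
Conditions: MOMCl (2.0 equiv), i-Pr2NEt, DMF, 0 °C → rt
Reagents that add atoms: chloromethyl methyl ether (MOMCl), COCCl
Why: Williamson-type O-alkylation with a reactive α-chloro ether; the three hydroxyls are equivalent, so two equivalents of MOMCl should give a statistical mixture from which the bis-ether is taken by chromatography while the mono-ether is resubmitted.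

Step 2
Reactants: 2 3,5-bis(methoxymethoxy)phenol; 3 allyl bromide
Product: 4 1-(allyloxy)-3,5-bis(methoxymethoxy)benzene
Conditions: K2CO3, acetone, reflux
Reagents that add atoms: none
Why: Williamson ether synthesis at the only free phenol, where carbonate in acetone favours O- over C-allylation.

Step 3
Reactants: 4 1-(allyloxy)-3,5-bis(methoxymethoxy)benzene
Product: 6 2-allyl-3,5-bis(methoxymethoxy)phenol, via allyl cyclohexadienone 5 (not isolated)
Conditions: PhNEt2, 195 °C, sealed tube, Ar
Reagents that add atoms: none
Why: Aromatic Claisen rearrangement ([3,3] shift, then tautomerisation); both ortho positions are equivalent, so one regioisomer is expected, and the basic medium keeps the MOM acetals intact.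

Step 4
Reactants: 7 5-bromovanillin
Product: 8 3-bromo-4,5-dihydroxybenzaldehyde
Conditions: AlCl3, pyridine, CH2Cl2, reflux; then 2 M HCl
Reagents that add atoms: none
Why: Lewis-acid-assisted aryl methyl ether cleavage, in which aluminium chelated between the free 4-OH and the neighbouring OMe activates the methyl group for SN2 removal by pyridine and leaves aldehyde and bromide untouched.

Step 5
Reactants: 8 3-bromo-4,5-dihydroxybenzaldehyde
Product: 9 3-bromo-4,5-bis(methoxymethoxy)benzaldehyde
Conditions: MOMCl (3 equiv), i-Pr2NEt, CH2Cl2, 0 °C → rt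
Reagents that add atoms: chloromethyl methyl ether (MOMCl), COCCl
Why: Exhaustive O-alkylation of the acidic catechol hydroxyls with MOMCl under amine base, conditions to which the aldehyde and the aryl bromide are inert.

Step 6
Reactants: 9 3-bromo-4,5-bis(methoxymethoxy)benzaldehyde
Product: 10 3-bromo-4,5-bis(methoxymethoxy)benzoic acid
Conditions: NaClO2, NaH2PO4, 2-methyl-2-butene, t-BuOH/H2O, rt
Reagents that add atoms: sodium chlorite, [Na+].[O-]Cl=O
Why: Pinnick oxidation, whose phosphate-buffered mild acidity spares the MOM acetals while the alkene scavenges hypochlorous acid and so prevents ring chlorination.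

Step 7
Reactants: 6 2-allyl-3,5-bis(methoxymethoxy)phenol; 10 3-bromo-4,5-bis(methoxymethoxy)benzoic acid
Product: 11 2-allyl-3,5-bis(methoxymethoxy)phenyl 3-bromo-4,5-bis(methoxymethoxy)benzoate
Conditions: EDC·HCl, DMAP, CH2Cl2, 0 °C → rt
Reagents that add atoms: none
Why: Steglich-type carbodiimide esterification, in which DMAP relays the acyl group to the moderately hindered phenol under neutral conditions and thereby installs the O1–C2–C1' unit.

Step 8
Reactants: 11 2-allyl-3,5-bis(methoxymethoxy)phenyl 3-bromo-4,5-bis(methoxymethoxy)benzoate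
Product: 13 2-(2-oxoethyl)-3,5-bis(methoxymethoxy)phenyl 3-bromo-4,5-bis(methoxymethoxy)benzoate, via vicinal diol 12 (not isolated)
Conditions: OsO4 (2 mol %), NaIO4 (4 equiv), 2,6-lutidine, dioxane/H2O, rt; used at once
Reagents that add atoms: OsO4 (catalytic oxygen carrier), O=[Os](=O)(=O)=O; NaIO4 (ultimate oxygen source), [Na+].[O-]I(=O)(=O)=O
Why: Lemieux–Johnson oxidative cleavage of the only alkene, chosen over ozone because of the electron-rich rings, with lutidine buffering and in situ glycol cleavage outrunning acyl migration from O1.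

Step 9
Reactants: 13 2-(2-oxoethyl)-3,5-bis(methoxymethoxy)phenyl 3-bromo-4,5-bis(methoxymethoxy)benzoate
Product: 15 2-[3-bromo-4,5-bis(methoxymethoxy)phenyl]-5,7-bis(methoxymethoxy)-4H-chromene, via titanium 2,3-diolate 14 (not isolated)
Conditions: TiCl3 (10 equiv), Zn dust (25 equiv), pyridine (5 equiv), DME, reflux 2 h; then 13 by syringe pump over 20 h (final ca. 3 mM), reflux, Ar; aq. K2CO3 work-up, basic Al2O3
Reagents that add atoms: none
Why: Low-valent titanium reduces the more easily reduced aldehyde C3=O to a titanium ketyl, which adds to the neighbouring ester carbon C2 to give the titanium-bound 2,3-diolate 14, and further reduction expels both oxygens as titanium oxide, leaving C2=C3 with O1 still on C2. The closest known reaction type is the McMurry-type oxo-ester cyclisation of acyloxy carbonyl compounds to benzofurans and cyclic enol ethers, used here one ring size larger. Ring C closes in a 6-exo-trig mode, since C3 attacks C2 while the ester C=O lies outside the new ring. No stereocentre is formed because C2 and C3 both become sp2. The step needs ester–aldehyde cross-coupling rather than aldehyde–aldehyde pinacol or alkene dimerisation, which the ortho arrangement of acyloxy group and acetaldehyde arm on ring A secures together with slow addition at high dilution. Pyridine tempers the Lewis-acidic titanium and zinc chlorides so that the MOM acetals and the acid-labile enol ether should survive, and aryl bromides are normally inert to this reagent.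

Step 10
Reactants: 15 2-[3-bromo-4,5-bis(methoxymethoxy)phenyl]-5,7-bis(methoxymethoxy)-4H-chromene
Product: 17 (2R,3S)-2-[3-bromo-4,5-bis(methoxymethoxy)phenyl]-5,7-bis(methoxymethoxy)chroman-3-ol, via C3 isopinocampheylborane 16 (not isolated)
Conditions: IpcBH2 [from (+)-α-pinene] (1.2 equiv), THF, −25 → 0 °C; then 3 M NaOH, 30% H2O2, 0 °C
Reagents that add atoms: hydrogen peroxide, OO
Why: Brown asymmetric hydroboration–oxidation: O1 and the C2 aryl group both direct boron to C3, the four-centre syn addition places H on C2 and B on C3 on one face, the isopinocampheyl group (the reagent type suited to trisubstituted 1-arylcycloalkenes) selects that face, and oxidation with retention gives the 2,3-trans (2R,3S) alcohol.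

Step 11
Reactants: 17 (2R,3S)-2-[3-bromo-4,5-bis(methoxymethoxy)phenyl]-5,7-bis(methoxymethoxy)chroman-3-ol
Product: 18 (2R,3S)-2-[3-bromo-4,5-bis(methoxymethoxy)phenyl]-5,7-bis(methoxymethoxy)-3-(triethylsilyloxy)chromane
Conditions: TESCl, imidazole, CH2Cl2, 0 °C → rt
Reagents that add atoms: chlorotriethylsilane (TESCl), CC[Si](Cl)(CC)CC
Why: Imidazole-promoted silylation of the single free alcohol removes the acidic proton before metalation and touches neither stereocentre.

Step 12
Reactants: 18 (2R,3S)-2-[3-bromo-4,5-bis(methoxymethoxy)phenyl]-5,7-bis(methoxymethoxy)-3-(triethylsilyloxy)chromane; 19 geranyl bromide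
Product: 22 (2R,3S)-2-{3-[(2E)-3,7-dimethylocta-2,6-dien-1-yl]-4,5-bis(methoxymethoxy)phenyl}-5,7-bis(methoxymethoxy)-3-(triethylsilyloxy)chromane, via aryllithium 20 (not isolated), via arylcopper 21 (not isolated)
Conditions: n-BuLi (1.05 equiv), THF, −78 °C, 15 min; CuBr·SMe2 (1.1 equiv), −78 → −40 °C; 19 (1.3 equiv), −78 → 0 °C
Reagents that add atoms: none
Why: Bromine–lithium exchange (faster than any deprotonation at −78 °C and stabilised by the ortho MOM oxygen), transmetalation to copper and SN2 allylic substitution at the primary carbon of 19, where attack at the fully substituted γ-carbon is sterically disfavoured, so the linear E chain is kept and C2 and C3 are untouched.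

Step 13
Reactants: 22 (2R,3S)-2-{3-[(2E)-3,7-dimethylocta-2,6-dien-1-yl]-4,5-bis(methoxymethoxy)phenyl}-5,7-bis(methoxymethoxy)-3-(triethylsilyloxy)chromane
Product: 23 (2R,3S)-2-{3-[(2E)-3,7-dimethylocta-2,6-dien-1-yl]-4,5-dihydroxyphenyl}chromane-3,5,7-triol
Conditions: 1.25 M HCl in degassed MeOH, Ar, 0 → 40 °C
Reagents that add atoms: none
Why: Acid-catalysed acetal exchange of the four aryl MOM ethers with methanol (the C1 unit leaves as dimethoxymethane and so does not reach nucleophilic ring A) together with methanolysis of the labile TES ether, under dilute acid, mild warming and exclusion of air so that the ortho-geranyl phenol should not cyclise and C2 and C3 keep their configuration.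

Compound list
1 | phloroglucinol | Oc1cc(O)cc(O)c1 | starting material
2 | 3,5-bis(methoxymethoxy)phenol | COCOc1cc(O)cc(OCOC)c1 | intermediate
3 | allyl bromide | C=CCBr | starting material
4 | 1-(allyloxy)-3,5-bis(methoxymethoxy)benzene | C=CCOc1cc(OCOC)cc(OCOC)c1 | intermediate
5 | 6-allyl-3,5-bis(methoxymethoxy)cyclohexa-2,4-dien-1-one (racemic) | O=C1C=C(OCOC)C=C(OCOC)C1CC=C | intermediate (not isolated)
6 | 2-allyl-3,5-bis(methoxymethoxy)phenol | C=CCc1c(O)cc(OCOC)cc1OCOC | intermediate
7 | 5-bromovanillin | COc1cc(C=O)cc(Br)c1O | starting material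
8 | 3-bromo-4,5-dihydroxybenzaldehyde | O=Cc1cc(O)c(O)c(Br)c1 | intermediate
9 | 3-bromo-4,5-bis(methoxymethoxy)benzaldehyde | O=Cc1cc(Br)c(OCOC)c(OCOC)c1 | intermediate
10 | 3-bromo-4,5-bis(methoxymethoxy)benzoic acid | OC(=O)c1cc(Br)c(OCOC)c(OCOC)c1 | intermediate
11 | 2-allyl-3,5-bis(methoxymethoxy)phenyl 3-bromo-4,5-bis(methoxymethoxy)benzoate | C=CCc1c(OC(=O)c2cc(Br)c(OCOC)c(OCOC)c2)cc(OCOC)cc1OCOC | intermediate
12 | 2-(2,3-dihydroxypropyl)-3,5-bis(methoxymethoxy)phenyl 3-bromo-4,5-bis(methoxymethoxy)benzoate (racemic) | OCC(O)Cc1c(OC(=O)c2cc(Br)c(OCOC)c(OCOC)c2)cc(OCOC)cc1OCOC | intermediate (not isolated)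
13 | 2-(2-oxoethyl)-3,5-bis(methoxymethoxy)phenyl 3-bromo-4,5-bis(methoxymethoxy)benzoate | Brc1cc(C(=O)Oc2cc(OCOC)cc(OCOC)c2CC=O)cc(OCOC)c1OCOC | intermediate
14 | titanium-bound cis-2,3-diolate of the 2-arylchromane, drawn formally as its TiCl2 chelate (racemic) | Cl[Ti]1(Cl)OC2Cc3c(OCOC)cc(OCOC)cc3OC2(O1)c4cc(Br)c(OCOC)c(OCOC)c4 | intermediate (not isolated)
15 | 2-[3-bromo-4,5-bis(methoxymethoxy)phenyl]-5,7-bis(methoxymethoxy)-4H-chromene | Brc1cc(C2=CCc3c(OCOC)cc(OCOC)cc3O2)cc(OCOC)c1OCOC | intermediate
16 | (isopinocampheyl)[2-aryl-5,7-bis(methoxymethoxy)chroman-3-yl]borane, boron on C3 cis to the new H on C2 and trans to the aryl group | C[C@H]1[C@H](B[C@H]3Cc4c(OCOC)cc(OCOC)cc4O[C@@H]3c5cc(Br)c(OCOC)c(OCOC)c5)C[C@@H]2C[C@H]1C2(C)C | intermediate (not isolated)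
17 | (2R,3S)-2-[3-bromo-4,5-bis(methoxymethoxy)phenyl]-5,7-bis(methoxymethoxy)chroman-3-ol (2,3-trans) | Brc1cc([C@H]2Oc3cc(OCOC)cc(OCOC)c3C[C@@H]2O)cc(OCOC)c1OCOC | intermediate
18 | 3-O-triethylsilyl ether of 17 | Brc1cc([C@H]2Oc3cc(OCOC)cc(OCOC)c3C[C@@H]2O[Si](CC)(CC)CC)cc(OCOC)c1OCOC | intermediate
19 | geranyl bromide, (2E) | CC(C)=CCC/C(C)=C/CBr | starting material
20 | C5' aryllithium derived from 18 | [Li]c1cc([C@H]2Oc3cc(OCOC)cc(OCOC)c3C[C@@H]2O[Si](CC)(CC)CC)cc(OCOC)c1OCOC | intermediate (not isolated)
21 | C5' arylcopper derived from 20 | [Cu]c1cc([C@H]2Oc3cc(OCOC)cc(OCOC)c3C[C@@H]2O[Si](CC)(CC)CC)cc(OCOC)c1OCOC | intermediate (not isolated)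
22 | (2R,3S)-2-{3-[(2E)-3,7-dimethylocta-2,6-dien-1-yl]-4,5-bis(methoxymethoxy)phenyl}-5,7-bis(methoxymethoxy)-3-(triethylsilyloxy)chromane | CC(C)=CCC/C(C)=C/Cc1cc([C@H]2Oc3cc(OCOC)cc(OCOC)c3C[C@@H]2O[Si](CC)(CC)CC)cc(OCOC)c1OCOC | intermediate
23 | (2R,3S)-2-{3-[(2E)-3,7-dimethylocta-2,6-dien-1-yl]-4,5-dihydroxyphenyl}chromane-3,5,7-triol (2,3-trans) | CC(C)=CCC/C(C)=C/Cc1cc([C@H]2Oc3cc(O)cc(O)c3C[C@@H]2O)cc(O)c1O | target

Total step count: 13.
Longest linear sequence: 10 steps (steps 1–3 or 4–6, then steps 7–13).

Steps most likely to fail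

1. Step 9.
- Risks: intermolecular pinacol-type coupling of the aldehyde; collapse of the tetrahedral adduct with acyl transfer away from O1; Lewis-acid loss of MOM groups; hydrolysis or double-bond migration of the enol ether during isolation.
- Fallback: it sets out from 11 and comes back at 15, forming the same C2=C3 bond by carbene chemistry instead of reductive coupling. Petasis methylenation of the ester carbonyl with Cp2TiMe2 in toluene at 70 °C should give the α-aryloxystyrene 2-allyl-1-{[1-(3-bromo-4,5-bis(methoxymethoxy)phenyl)ethenyl]oxy}-3,5-bis(methoxymethoxy)benzene F1. Ring-closing metathesis of its enol ether alkene with the allyl group, using second-generation Grubbs catalyst in toluene at 70 °C, then closes ring C with loss of ethene and delivers 15.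

2. Step 10.
- Risks: poor facial selectivity on a hindered, benzo-fused enol ether; sluggish addition with dissociation of α-pinene from the reagent; β-elimination of boron and aryloxide that opens ring C before oxidation.
- Fallback: it sets out from 15 and comes back at 17, replacing reagent control by resolution. Hydroboration with BH3·SMe2 and NaOH/H2O2 oxidation should give the racemic trans alcohol, that is 17 together with its (2S,3R) enantiomer F2. Esterification with (S)-O-methylmandelic acid (EDC·HCl, catalytic DMAP, CH2Cl2, 0 °C) gives the (2R,3S)-configured (S)-O-methylmandelate ester F3 and the (2S,3R)-configured (S)-O-methylmandelate ester F4. These are separated by chromatography or crystallisation, and LiOH in THF/H2O releases 17 from the former.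

3. Step 13.
- Risks: acid-induced cyclisation of the geranyl chain onto the neighbouring 4'-phenol; alkylation of ring A by the released C1 fragment; acid-promoted opening of the C2–O1 bond with erosion of the C2 configuration; air oxidation of the catechol.
- Fallback: it sets out from 22 and comes back at 23, avoiding Brønsted acid altogether. Treatment with TESOTf and 2,2'-bipyridyl in CH2Cl2 at 0 °C exchanges each aryl MOM acetal directly for a silyl ether and should give the pentakis(triethylsilyl) ether of the target F5. This is desilylated with Et3N·3HF in THF at 0 °C under argon to 23.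

Further compounds
F1 | step 9 | 2-allyl-1-{[1-(3-bromo-4,5-bis(methoxymethoxy)phenyl)ethenyl]oxy}-3,5-bis(methoxymethoxy)benzene | C=CCc1c(OC(=C)c2cc(Br)c(OCOC)c(OCOC)c2)cc(OCOC)cc1OCOC
F2 | step 10 | (2S,3R)-2-[3-bromo-4,5-bis(methoxymethoxy)phenyl]-5,7-bis(methoxymethoxy)chroman-3-ol | Brc1cc([C@@H]2Oc3cc(OCOC)cc(OCOC)c3C[C@H]2O)cc(OCOC)c1OCOC
F3 | step 10 | (2R,3S)-2-[3-bromo-4,5-bis(methoxymethoxy)phenyl]-5,7-bis(methoxymethoxy)chroman-3-yl (S)-2-methoxy-2-phenylacetate | Brc1cc([C@H]2Oc3cc(OCOC)cc(OCOC)c3C[C@@H]2OC(=O)[C@@H](OC)c4ccccc4)cc(OCOC)c1OCOC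
F4 | step 10 | (2S,3R)-2-[3-bromo-4,5-bis(methoxymethoxy)phenyl]-5,7-bis(methoxymethoxy)chroman-3-yl (S)-2-methoxy-2-phenylacetate | Brc1cc([C@@H]2Oc3cc(OCOC)cc(OCOC)c3C[C@H]2OC(=O)[C@@H](OC)c4ccccc4)cc(OCOC)c1OCOC
F5 | step 13 | (2R,3S)-2-{3-[(2E)-3,7-dimethylocta-2,6-dien-1-yl]-4,5-bis(triethylsilyloxy)phenyl}-3,5,7-tris(triethylsilyloxy)chromane | CC(C)=CCC/C(C)=C/Cc1cc([C@H]2Oc3cc(O[Si](CC)(CC)CC)cc(O[Si](CC)(CC)CC)c3C[C@@H]2O[Si](CC)(CC)CC)cc(O[Si](CC)(CC)CC)c1O[Si](CC)(CC)CC
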